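**Plan**

1. Numbering follows octahydro-1H-indene: ring B = C1 (carries C1′, the CH(OAc)CH3 carbon), C2 (ketone), C3, C3a, C7a; ring A = C3a, C4 (=CH2), C5, C6, C7 (carries the oxirane carbon C2″), C7a; α is the face of H3a/H7a, β the opposite face.
2. Retrosynthetic cuts, in order: the three acyl–O bonds; C4=CH2, then C4 itself out of ring A (C4–C3a and C4–C5, leaving a cis-bicyclo[3.3.0]octan-5-one); the oxirane and the methyl ester back to a γ-lactone that bridges O6 and the C7 side chain, then to a butenolide; ring B (C7a–C3a, C1–C2, C2–C3) by Pauson–Khand; C6–C5 by vinylogous aldol; C7a–C7 by Sonogashira.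
3. Forward: alkynyl butenolide → aldol → Pauson–Khand closes ring B together with a five-membered ring A (C4 missing) → hydrogenation → lactone turned into glycidate and C6 ester → C5 ketone → one-carbon expansion of ring A to six members → exocyclic methylene, C5 ester, acetate, ketone release.
4. Stereochemistry: C1′ from (S)-but-3-yn-2-ol; C6 (and a temporary C5 carbinol) from the catalyst-controlled aldol; C3a from the Pauson–Khand step (exo silyl ether); C1, C7a and C7 from all-cis hydrogenation on the convex face; C2″ from convex-face epoxidation of the temporary lactone; C5 from axial hydride delivery followed by Mitsunobu inversion; the acyl stereocenter from (S)-3-methylpentanoic acid.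
5. Enabling feature: in ring A the oxygenated C5 lies between the oxygenated C6 and the methylene carbon C4, which is bonded to the fusion atom C3a. With C4 absent, C5 as a ketone has one α-carbon (C6) deactivated by its acyloxy group, so an inserted diazo carbon should enter only the C5–C3a bond, become C4, and be held in an enol silane for methylenation.
6. Helpers that are removed again: the γ-lactone ring (step 10), the C5 silyloxy stereocenter (step 13), the C2 ketal (step 20).

Key step: step 14

Assumption: (S)-BINOL is taken as the ligand antipode that favors the (5R,1′R) aldol adduct in step 3 (the (R)-ligand is used if the sense proves opposite); compounds 3, 18 and 28 are taken as commercial.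

**Route**

Step 1
Reactants: 1 (S)-but-3-yn-2-ol
Product: 2 (S)-tert-butyl(but-3-yn-2-yloxy)dimethylsilane
Conditions: TBSCl, imidazole, DMF, 0 °C → rt
Reagents that add atoms: tert-butyldimethylsilyl chloride, CC(C)(C)[Si](C)(C)Cl
Why: Imidazole-mediated silylation of a secondary alcohol; the carbinol stereocenter is not touched, so the S configuration is carried into C1′.

Step 2
Reactants: 2 (S)-tert-butyl(but-3-yn-2-yloxy)dimethylsilane; 3 4-bromofuran-2(5H)-one
Product: 4 (S)-4-[3-(tert-butyldimethylsilyloxy)but-1-yn-1-yl]furan-2(5H)-one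
Conditions: Pd(PPh3)2Cl2 (3 mol %), CuI (6 mol %), i-Pr2NH, THF, rt
Reagents that add atoms: none
Why: Sonogashira coupling; the β-bromobutenolide is a vinylogous acyl bromide that should undergo fast oxidative addition, and no stereocenter is formed.

Step 3
Reactants: 4 (S)-4-[3-(tert-butyldimethylsilyloxy)but-1-yn-1-yl]furan-2(5H)-one; 5 acrolein
Product: 7 (R)-5-[(R)-1-hydroxyprop-2-en-1-yl]-4-[(S)-3-(tert-butyldimethylsilyloxy)but-1-yn-1-yl]furan-2(5H)-one, via silyloxyfuran 6 (not isolated)
Conditions: TMSOTf, Et3N, CH2Cl2, 0 °C; pentane trituration, concentration; then 5, Ti(OiPr)4/(S)-BINOL (20 mol %), Et2O, −20 °C; 1 M HCl work-up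
Reagents that add atoms: none
Why: Vinylogous Mukaiyama aldol reaction in which furan 6 attacks the aldehyde through C5 in an open transition state that should favor the threo (syn) adduct, the BINOL–titanium catalyst should set the absolute sense, and the C5 epimers are diastereomers (remote S center) that should be separable.

Step 4
Reactants: 7 (R)-5-[(R)-1-hydroxyprop-2-en-1-yl]-4-[(S)-3-(tert-butyldimethylsilyloxy)but-1-yn-1-yl]furan-2(5H)-one
Product: 8 triethylsilyl ether of 7
Conditions: TESCl, imidazole, CH2Cl2, 0 °C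
Reagents that add atoms: chlorotriethylsilane, CC[Si](Cl)(CC)CC
Why: Silylation of the allylic alcohol; the bulky silyl ether steers step 5 and later distinguishes O5 from O6.

Step 5
Reactants: 8 triethylsilyl ether of 7
Product: 9 tricyclic dienone lactone (ring B enone, five-membered ring A, fused butenolide)
Conditions: [Rh(CO)2Cl]2 (5 mol %), CO (1 atm), toluene, 110 °C
Reagents that add atoms: carbon monoxide, [C-]#[O+]
Why: Intramolecular Pauson–Khand [2+2+1] cycloaddition of the 1,6-enyne closes ring B and the five-membered ring A; the allylic silyl ether should take the exo position, cis to the new H3a, which sets C3a relative to C6.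

Step 6
Reactants: 9 tricyclic dienone lactone
Product: 10 all-cis keto lactone
Conditions: H2 (3 atm), 5% Rh/Al2O3, EtOAc, rt
Reagents that add atoms: none
Why: Heterogeneous hydrogenation should saturate both C=C bonds from the convex α face (the face of H3a and H6, since β-face addition would lead to trans-fused five-membered rings), setting C1, C7a and C7 all-cis, with rhodium on alumina chosen to limit hydrogenolysis of the allylic C–O bonds.

Step 7
Reactants: 10 all-cis keto lactone
Product: 11 C2 ethylene ketal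
Conditions: (TMSOCH2)2, TMSOTf (5 mol %), CH2Cl2, −78 → −20 °C
Reagents that add atoms: 1,2-bis(trimethylsilyloxy)ethane, C[Si](C)(C)OCCO[Si](C)(C)C
Why: Noyori ketalization masks the ring-B ketone under aprotic low-temperature conditions that should neither cleave the TES ether nor epimerize C1, and the lactone carbonyl does not react.

Step 8
Reactants: 11 C2 ethylene ketal
Product: 14 α-methylene lactone, via Mannich base 12 (not isolated), via methiodide 13 (not isolated)
Conditions: LDA, THF, −78 °C; Me2N=CH2+ I−, −78 °C → rt; then MeI, CH2Cl2/MeOH; then aq. NaHCO3, rt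
Reagents that add atoms: Eschenmoser's salt (N,N-dimethylmethyleneiminium iodide), C[N+](C)=C.[I-]
Why: Mannich reaction of the lactone enolate (the only enolizable position left) followed by quaternization and Hofmann-type elimination, the standard α-methylenation of γ-lactones.

Step 9
Reactants: 14 α-methylene lactone
Product: 15 spiro-epoxy lactone
Conditions: t-BuOOH, DBU, CH2Cl2, 0 °C → rt
Reagents that add atoms: tert-butyl hydroperoxide, CC(C)(C)OO
Why: Nucleophilic (Weitz–Scheffer-type) epoxidation in which the peroxide adds to the exocyclic CH2 and the lactone enolate closes on oxygen from the exposed convex face (the concave face is covered by rings A and B), which sets the quaternary oxirane carbon C2″.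

Step 10
Reactants: 15 spiro-epoxy lactone
Product: 17 hydroxy methyl ester, via lithium carboxylate 16 (not isolated)
Conditions: LiOH·H2O, THF/H2O (3:1), 0 °C; concentration; then MeI, DMF, 0 °C → rt
Reagents that add atoms: lithium hydroxide, [Li+].[OH-]; iodomethane, CI
Why: Saponification of the strained, α-oxygen-activated lactone followed by SN2 alkylation of the carboxylate; no acid is used, so relactonization to the congested cis,syn,cis tricycle should be slow and the ester-deactivated oxirane should survive.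

Step 11
Reactants: 17 hydroxy methyl ester; 18 (E)-3-methylpent-2-enoic acid
Product: 19 C6 enoate
Conditions: DCC, DMAP (0.2 equiv), CH2Cl2, 0 °C → rt
Reagents that add atoms: none
Why: Steglich esterification of the only free hydroxyl; carbodiimide activation avoids the acid chloride/amine conditions that deconjugate β,β-disubstituted enoates, so the E geometry should be kept.

Step 12
Reactants: 19 C6 enoate
Product: 20 C5 alcohol
Conditions: HF·pyridine, pyridine, THF, 0 °C
Reagents that add atoms: none
Why: Fluoride-mediated desilylation; a secondary TES ether should be cleaved by buffered HF·pyridine much faster than the secondary TBS ether.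

Step 13
Reactants: 20 C5 alcohol
Product: 21 4-nor C5 ketone (cis-bicyclo[3.3.0]octanone)
Conditions: Dess–Martin periodinane, NaHCO3, CH2Cl2, 0 °C → rt
Reagents that add atoms: none
Why: Dess–Martin oxidation under buffered conditions that should not epimerize the α-acyloxy carbon C6; the temporary C5 stereocenter is removed here.

Step 14
Reactants: 21 4-nor C5 ketone
Product: 23 ring-expanded trimethylsilyl enol ether (C4=C5), via α-silyl ketone 22 (not isolated)
Conditions: TMSCHN2 (1.5 equiv), Sc(OTf)3 (10 mol %), toluene, −78 → 0 °C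
Reagents that add atoms: (trimethylsilyl)diazomethane, C[Si](C)(C)C=[N+]=[N-]
Why: Sc(OTf)3 activates the C5 ketone, the diazo carbon adds to it, and loss of N2 from the betaine is coupled to a 1,2-shift of C3a (anti to the leaving N2, with retention at C3a) to give α-silyl ketone 22, which passes by a 1,3-silyl shift from carbon to oxygen into enol silane 23. The closest known reaction type is the Lewis-acid-catalysed Tiffeneau–Demjanov-type homologation of cycloalkanones with trimethylsilyldiazomethane. No ring is closed: ring A grows from five to six members by insertion of the new C4 between C5 and C3a (ring enlargement by 1,2-alkyl shift). No lasting stereocenter is created, since the C4–Si center is erased by the silyl shift and C3a, C6 and C7 are untouched. The step needs migration of C3a in preference to C6, which the electron-withdrawing acyloxy group on C6 should secure, and chemoselectivity for the ketone, which should follow because the ring-B ketone is a ketal, the β,β-disubstituted enoate is slow in dipolar cycloaddition at low temperature, and the ester-deactivated oxirane resists the Lewis acid. The enol silane fixes enolization toward C4, so the methylene can be placed in step 15 without competition from C6.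

Step 15
Reactants: 23 ring-expanded trimethylsilyl enol ether
Product: 26 α-methylene ketone, via Mannich base 24 (not isolated), via methiodide 25 (not isolated)
Conditions: Me2N=CH2+ I−, CH2Cl2, rt; then MeI; then aq. NaHCO3, rt
Reagents that add atoms: Eschenmoser's salt (N,N-dimethylmethyleneiminium iodide), C[N+](C)=C.[I-]
Why: Mannich reaction of the regiodefined silyl enol ether at C4, then quaternization and elimination under weak base, which should leave the α-acyloxy center C6 untouched.

Step 16
Reactants: 26 α-methylene ketone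
Product: 27 5β-allylic alcohol
Conditions: NaBH4, CeCl3·7H2O, MeOH, −78 °C
Reagents that add atoms: none
Why: Luche 1,2-reduction; hydride should add axially from the α face, anti to the axial 6β-acyloxy group (Felkin–Anh), giving the 5β (equatorial) alcohol while esters and oxirane are untouched.

Step 17
Reactants: 27 5β-allylic alcohol; 28 (S)-3-methylpentanoic acid
Product: 29 5α-(S)-3-methylpentanoate
Conditions: PPh3, DIAD, toluene, 0 °C → rt
Reagents that add atoms: none
Why: Mitsunobu esterification with SN2 inversion at C5 installs the ester on the α face; the cis 6β-acyloxy group lies syn to the leaving group and cannot participate.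

Step 18
Reactants: 29 5α-(S)-3-methylpentanoate
Product: 30 C1′ alcohol
Conditions: HF·pyridine, pyridine, THF, 0 °C → rt
Reagents that add atoms: none
Why: Fluoride-mediated cleavage of the secondary TBS ether under buffered conditions that should spare the ketal, the esters and the oxirane.

Step 19
Reactants: 30 C1′ alcohol
Product: 31 C1′ acetate
Conditions: Ac2O, pyridine, 0 °C → rt
Reagents that add atoms: acetic anhydride, CC(=O)OC(C)=O
Why: Acetylation of the only free hydroxyl; the C2 ketone is still masked, so no β-elimination can occur.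

Step 20
Reactants: 31 C1′ acetate
Product: 32 target CNP0109740.1
Conditions: PPTS (0.3 equiv), acetone/H2O (10:1), 45 °C
Reagents that add atoms: water, O
Why: Mild acid-catalysed ketal hydrolysis releases the C2 ketone last, so the β-acetoxy ketone never meets base and C1 should keep its configuration.

**Compound list**

1 | (S)-but-3-yn-2-ol | C[C@H](O)C#C | starting material
2 | (S)-tert-butyl(but-3-yn-2-yloxy)dimethylsilane | C[C@H](O[Si](C)(C)C(C)(C)C)C#C | intermediate
3 | 4-bromofuran-2(5H)-one | O=C1C=C(Br)CO1 | starting material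
4 | (S)-4-[3-(tert-butyldimethylsilyloxy)but-1-yn-1-yl]furan-2(5H)-one | C[C@H](O[Si](C)(C)C(C)(C)C)C#CC1=CC(=O)OC1 | intermediate
5 | acrolein (prop-2-enal) | C=CC=O | starting material
6 | 2-(trimethylsilyloxy)-4-[(S)-3-(tert-butyldimethylsilyloxy)but-1-yn-1-yl]furan | C[C@H](O[Si](C)(C)C(C)(C)C)C#Cc1coc(O[Si](C)(C)C)c1 | intermediate
7 | (R)-5-[(R)-1-hydroxyprop-2-en-1-yl]-4-[(S)-3-(tert-butyldimethylsilyloxy)but-1-yn-1-yl]furan-2(5H)-one | C=C[C@@H](O)[C@@H]1OC(=O)C=C1C#C[C@H](C)O[Si](C)(C)C(C)(C)C | intermediate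
8 | (R)-5-[(R)-1-(triethylsilyloxy)prop-2-en-1-yl]-4-[(S)-3-(tert-butyldimethylsilyloxy)but-1-yn-1-yl]furan-2(5H)-one | C=C[C@@H](O[Si](CC)(CC)CC)[C@@H]1OC(=O)C=C1C#C[C@H](C)O[Si](C)(C)C(C)(C)C | intermediate
9 | tricyclic dienone lactone: ring A five-membered (C3a, C5, C6, C7, C7a; C4 absent), C1=C7a and C7=C(lactone α) double bonds, C2 ketone, butenolide fused at C6–C7 with O on C6, 3aα-H, 6α-H, 5α-OTES, C1′ (S)-OTBS | CC[Si](CC)(CC)O[C@@H]1[C@H]2CC(=O)C([C@H](C)O[Si](C)(C)C(C)(C)C)=C2C3=CC(=O)O[C@H]31 | intermediate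
10 | all-cis keto lactone: 1α-H, 3aα-H, 7aα-H, 7α-H, 6α-H; γ-lactone on the β face across C6–C7; 5α-OTES; C2 ketone | CC[Si](CC)(CC)O[C@@H]1[C@H]2CC(=O)[C@@H]([C@H](C)O[Si](C)(C)C(C)(C)C)[C@H]2[C@H]3CC(=O)O[C@H]31 | intermediate
11 | C2 ethylene ketal of 10 | CC[Si](CC)(CC)O[C@@H]1[C@H]2CC4(OCCO4)[C@@H]([C@H](C)O[Si](C)(C)C(C)(C)C)[C@H]2[C@H]3CC(=O)O[C@H]31 | intermediate
12 | α-(dimethylaminomethyl) lactone (Mannich base, mixture at the lactone α-carbon) | CC[Si](CC)(CC)O[C@@H]1[C@H]2CC4(OCCO4)[C@@H]([C@H](C)O[Si](C)(C)C(C)(C)C)[C@H]2[C@H]3C(CN(C)C)C(=O)O[C@H]31 | intermediate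
13 | trimethylammonium iodide of 12 | CC[Si](CC)(CC)O[C@@H]1[C@H]2CC4(OCCO4)[C@@H]([C@H](C)O[Si](C)(C)C(C)(C)C)[C@H]2[C@H]3C(C[N+](C)(C)C)C(=O)O[C@H]31.[I-] | intermediate
14 | α-methylene lactone | CC[Si](CC)(CC)O[C@@H]1[C@H]2CC4(OCCO4)[C@@H]([C@H](C)O[Si](C)(C)C(C)(C)C)[C@H]2[C@H]3C(=C)C(=O)O[C@H]31 | intermediate
15 | spiro-epoxy lactone, oxirane oxygen on the convex (α) face of the lactone | CC[Si](CC)(CC)O[C@@H]1[C@H]2CC4(OCCO4)[C@@H]([C@H](C)O[Si](C)(C)C(C)(C)C)[C@H]2[C@H]3[C@@]5(CO5)C(=O)O[C@H]31 | intermediate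
16 | lithium oxirane-2-carboxylate with free 6β-OH (opened lactone) | CC[Si](CC)(CC)O[C@@H]1[C@H]2CC4(OCCO4)[C@@H]([C@H](C)O[Si](C)(C)C(C)(C)C)[C@H]2[C@@H]([C@]3(C(=O)[O-])CO3)[C@H]1O.[Li+] | intermediate
17 | methyl oxirane-2-carboxylate on C7, 6β-OH, 5α-OTES (4-nor skeleton) | CC[Si](CC)(CC)O[C@@H]1[C@H]2CC4(OCCO4)[C@@H]([C@H](C)O[Si](C)(C)C(C)(C)C)[C@H]2[C@@H]([C@]3(C(=O)OC)CO3)[C@H]1O | intermediate
18 | (E)-3-methylpent-2-enoic acid | CC/C(C)=C/C(=O)O | starting material
19 | 6β-[(E)-3-methylpent-2-enoate] of 17 | CC[Si](CC)(CC)O[C@@H]1[C@H]2CC4(OCCO4)[C@@H]([C@H](C)O[Si](C)(C)C(C)(C)C)[C@H]2[C@@H]([C@]3(C(=O)OC)CO3)[C@H]1OC(=O)/C=C(\C)CC | intermediate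
20 | 5α-alcohol (TES removed) | O[C@@H]1[C@H]2CC4(OCCO4)[C@@H]([C@H](C)O[Si](C)(C)C(C)(C)C)[C@H]2[C@@H]([C@]3(C(=O)OC)CO3)[C@H]1OC(=O)/C=C(\C)CC | intermediate
21 | 4-nor C5 ketone (cis-bicyclo[3.3.0]octanone with 6β-enoate, 7β-glycidate, C2 ketal) | O=C1[C@H]2CC4(OCCO4)[C@@H]([C@H](C)O[Si](C)(C)C(C)(C)C)[C@H]2[C@@H]([C@]3(C(=O)OC)CO3)[C@H]1OC(=O)/C=C(\C)CC | intermediate
22 | 4-(trimethylsilyl)hydrindan-5-one (ring A six-membered, mixture at C4) | C[Si](C)(C)C1[C@H]2CC4(OCCO4)[C@@H]([C@H](C)O[Si](C)(C)C(C)(C)C)[C@H]2[C@@H]([C@]3(C(=O)OC)CO3)[C@@H](OC(=O)/C=C(\C)CC)C1=O | intermediate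
23 | C4=C5 trimethylsilyl enol ether of the hydrindan-5-one | C[Si](C)(C)OC1=C[C@H]2CC4(OCCO4)[C@@H]([C@H](C)O[Si](C)(C)C(C)(C)C)[C@H]2[C@@H]([C@]3(C(=O)OC)CO3)[C@H]1OC(=O)/C=C(\C)CC | intermediate
24 | 4-(dimethylaminomethyl)hydrindan-5-one (Mannich base) | CN(C)CC1[C@H]2CC4(OCCO4)[C@@H]([C@H](C)O[Si](C)(C)C(C)(C)C)[C@H]2[C@@H]([C@]3(C(=O)OC)CO3)[C@@H](OC(=O)/C=C(\C)CC)C1=O | intermediate
25 | trimethylammonium iodide of 24 | C[N+](C)(C)CC1[C@H]2CC4(OCCO4)[C@@H]([C@H](C)O[Si](C)(C)C(C)(C)C)[C@H]2[C@@H]([C@]3(C(=O)OC)CO3)[C@@H](OC(=O)/C=C(\C)CC)C1=O.[I-] | intermediate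
26 | 4-methylenehydrindan-5-one | C=C1[C@H]2CC4(OCCO4)[C@@H]([C@H](C)O[Si](C)(C)C(C)(C)C)[C@H]2[C@@H]([C@]3(C(=O)OC)CO3)[C@@H](OC(=O)/C=C(\C)CC)C1=O | intermediate
27 | 5β-allylic alcohol | C=C1[C@H]2CC4(OCCO4)[C@@H]([C@H](C)O[Si](C)(C)C(C)(C)C)[C@H]2[C@@H]([C@]3(C(=O)OC)CO3)[C@@H](OC(=O)/C=C(\C)CC)[C@H]1O | intermediate
28 | (S)-3-methylpentanoic acid | CC[C@H](C)CC(=O)O | starting material
29 | 5α-[(S)-3-methylpentanoate], C1′ OTBS, C2 ketal | C=C1[C@H]2CC4(OCCO4)[C@@H]([C@H](C)O[Si](C)(C)C(C)(C)C)[C@H]2[C@@H]([C@]3(C(=O)OC)CO3)[C@@H](OC(=O)/C=C(\C)CC)[C@@H]1OC(=O)C[C@@H](C)CC | intermediate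
30 | C1′ alcohol | C=C1[C@H]2CC4(OCCO4)[C@@H]([C@H](C)O)[C@H]2[C@@H]([C@]3(C(=O)OC)CO3)[C@@H](OC(=O)/C=C(\C)CC)[C@@H]1OC(=O)C[C@@H](C)CC | intermediate
31 | C1′ acetate, C2 ethylene ketal | C=C1[C@H]2CC4(OCCO4)[C@@H]([C@H](C)OC(C)=O)[C@H]2[C@@H]([C@]3(C(=O)OC)CO3)[C@@H](OC(=O)/C=C(\C)CC)[C@@H]1OC(=O)C[C@@H](C)CC | intermediate
32 | methyl 2-[1β-((S)-1-acetoxyethyl)-4-methylene-5α-((S)-3-methylpentanoyloxy)-6β-((E)-3-methylpent-2-enoyloxy)-2-oxo-3aα,7aα-octahydroinden-7β-yl]oxirane-2-carboxylate (absolute configuration as in the SMILES) | C=C1[C@H]2CC(=O)[C@@H]([C@H](C)OC(C)=O)[C@H]2[C@@H]([C@]2(C(=O)OC)CO2)[C@@H](OC(=O)/C=C(\C)CC)[C@@H]1OC(=O)C[C@@H](C)CC | target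

**Step count**

Total step count: 20. Longest linear sequence: 20 steps (1 → 32); acids 18 and 28, bromide 3 and acrolein 5 enter as purchased materials.

**Steps most likely to fail, with fallbacks**

1. Step 14. Addition of the diazoalkane to the hindered α-acyloxy ketone may be slow, the betaine may collapse to a spiro-epoxide instead of migrating, or dipolar cycloaddition to the enoate may compete. The fallback sets out from 21 and comes back at 26. Addition of vinylmagnesium bromide with CeCl3 (THF, −78 °C) should give tertiary allylic alcohol F1. N-Bromosuccinimide (propylene oxide, i-PrOH, 0 °C) should then trigger a bromonium-induced semipinacol shift of C3a, again favored over the acyloxy-bearing C6, to give α-(bromomethyl) ketone F2. DBU should eliminate HBr to the α-methylene ketone 26.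

2. Step 6. Hydrogen may be delivered with poor facial selectivity, 1,4-addition may leave a tetrasubstituted C7=C7a alkene that resists reduction, and allylic C–O bonds may be hydrogenolysed. The fallback sets out from 9 and comes back at 10. Desilylation with HF·pyridine should give hydroxy dienone F3. Hydroxyl-directed homogeneous hydrogenation with [Ir(cod)(PCy3)(py)]PF6 and H2 in CH2Cl2 should deliver hydrogen from the α face, on which the C5 hydroxyl sits, to give hydroxy keto lactone F4. Resilylation (TESCl, imidazole) returns to 10.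

3. Step 3. Enantio- or diastereocontrol may be low, and conjugate addition to acrolein or its polymerization may compete. The fallback sets out from 4 (converted to furan 6 as in step 3) and comes back at 7. A substrate-controlled vinylogous aldol reaction of 6 with (R)-2,3-O-isopropylideneglyceraldehyde (BF3·OEt2, CH2Cl2, −78 °C) should give, through its known 4,5-threo-5,6-erythro preference, acetonide adduct F5 with the required 5R,1′S centers. Aqueous acetic acid should give triol F6. Thiocarbonyldiimidazole should close the terminal cyclic thionocarbonate F7, and Corey–Winter olefination (P(OMe)3, 110 °C) should deliver the vinyl carbinol 7.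

Further compounds
F1 | step 14 | 5-vinyl tertiary alcohol of the 4-nor skeleton (vinyl α, OH β) | C=C[C@]1(O)[C@H]2CC4(OCCO4)[C@@H]([C@H](C)O[Si](C)(C)C(C)(C)C)[C@H]2[C@@H]([C@]3(C(=O)OC)CO3)[C@H]1OC(=O)/C=C(\C)CC
F2 | step 14 | 4-(bromomethyl)hydrindan-5-one (mixture at C4) | BrCC1[C@H]2CC4(OCCO4)[C@@H]([C@H](C)O[Si](C)(C)C(C)(C)C)[C@H]2[C@@H]([C@]3(C(=O)OC)CO3)[C@@H](OC(=O)/C=C(\C)CC)C1=O
F3 | step 6 | 5α-hydroxy tricyclic dienone lactone (9 without TES) | O[C@@H]1[C@H]2CC(=O)C([C@H](C)O[Si](C)(C)C(C)(C)C)=C2C3=CC(=O)O[C@H]31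
F4 | step 6 | 5α-hydroxy all-cis keto lactone (10 without TES) | O[C@@H]1[C@H]2CC(=O)[C@@H]([C@H](C)O[Si](C)(C)C(C)(C)C)[C@H]2[C@H]3CC(=O)O[C@H]31
F5 | step 3 | (R)-5-[(S)-hydroxy((R)-2,2-dimethyl-1,3-dioxolan-4-yl)methyl] butenolide (D-arabino-type adduct) | CC1(C)OC[C@@H](O1)[C@@H](O)[C@@H]2OC(=O)C=C2C#C[C@H](C)O[Si](C)(C)C(C)(C)C
F6 | step 3 | triol from acetonide hydrolysis of F5 | OC[C@@H](O)[C@@H](O)[C@@H]1OC(=O)C=C1C#C[C@H](C)O[Si](C)(C)C(C)(C)C
F7 | step 3 | terminal cyclic thionocarbonate of F6 | S=C1OC[C@@H](O1)[C@@H](O)[C@@H]2OC(=O)C=C2C#C[C@H](C)O[Si](C)(C)C(C)(C)C
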